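**Strategy**

The plan cuts the three-carbon tether between C4 of ring B (the central furan) and C3 of ring C (the terminal furan) at both bonds to its middle carbon. The two outer carbons are furylmethyl CH2 groups, good electrophiles as bromides; the middle CH2 is introduced as C2 of 1,3-dithiane, which is lithiated and alkylated twice in one pot and thus serves as a methylene dianion. The precursor is bromide 16, which already holds ring B, the (S) methyl-bearing carbon and ring A (the furan that will carry the acrylic acid, here masked as a dioxolane); it is built by auxiliary-controlled allylation and two cross-couplings. Desulfurisation, acetal hydrolysis, Wittig olefination and saponification complete the route.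

Key step: step 9

Remark: the one-carbon substituent at C2 of ring A is carried through the key step as a 1,3-dioxolane (aldehyde oxidation level), which saves a reduction/oxidation pair; the stereocentre is (S) because CH2–ring B outranks the chain leading to ring A.

**Route**

Step 1
Reactants: 1 (R)-4-benzyl-3-propanoyl-1,3-oxazolidin-2-one; 2 allyl iodide (3-iodoprop-1-ene)
Product: 4 (R)-4-benzyl-3-[(S)-2-methylpent-4-enoyl]-1,3-oxazolidin-2-one, via sodium Z-enolate 3 (not isolated)
Conditions: NaN(SiMe3)2, THF, −78 °C; then 2, −78 → −40 °C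
Reagents that add atoms: sodium bis(trimethylsilyl)amide, [Na+].C[Si](C)(C)[N-][Si](C)(C)C (sodium held only by 3)
Why: Evans asymmetric alkylation: the chelated sodium Z-enolate 3 is shielded on one face by the benzyl group of the (R)-auxiliary, so allyl iodide should add to the open face and set the methyl-bearing carbon as (S).

Step 2
Reactants: 4
Product: 5 (S)-2-methylpent-4-en-1-ol
Conditions: LiBH4, MeOH (1 equiv), Et2O, 0 °C; careful concentration (volatile product)
Reagents that add atoms: none
Why: Reductive cleavage of the N-acyl oxazolidinone: hydride attacks the exocyclic carbonyl and the aldehyde released is reduced at once, which should give the primary alcohol without epimerising the adjacent stereocentre or touching the alkene.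

Step 3
Reactants: 5
Product: 6 (S)-5-iodo-4-methylpent-1-ene
Conditions: I2, PPh3, imidazole, CH2Cl2, 0 °C → rt
Reagents that add atoms: iodine, II
Why: Appel-type iodination: the alkoxyphosphonium ion formed from PPh3/I2 is displaced by iodide in an SN2 reaction at the primary carbon, one atom away from the stereocentre, which therefore keeps its configuration.

Step 4
Reactants: 6; 7 methyl 5-bromofuran-3-carboxylate
Product: 9 methyl 5-[(S)-2-methylpent-4-en-1-yl]furan-3-carboxylate, via alkylzinc iodide 8 (not isolated)
Conditions: Zn dust (I2-activated), DMA, 40 °C; then 7, Pd(OAc)2 (2 mol%), SPhos (4 mol%), THF, 40 °C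
Reagents that add atoms: zinc, [Zn] (held only by 8)
Why: Negishi coupling: zinc inserts into the primary C–I bond, and the alkylzinc iodide 8 transmetalates to the arylpalladium bromide formed by oxidative addition of zerovalent palladium into the ester-activated C5–Br bond of 7, with the bulky biarylphosphine favouring reductive elimination over beta-hydride elimination; ester and terminal alkene are inert to alkylzinc halides.

Step 5
Reactants: 10 4-bromo-2-furaldehyde
Product: 11 2-(4-bromofuran-2-yl)-1,3-dioxolane
Conditions: ethylene glycol, p-TsOH·H2O (cat.), toluene, reflux, Dean–Stark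
Reagents that add atoms: ethylene glycol, OCCO
Why: Acid-catalysed acetalisation driven by azeotropic removal of water; the electron-poor bromofuran ring tolerates catalytic acid and the dioxolane later withstands base, hydride and organometallic reagents.

Step 6
Reactants: 9; 11
Product: 13 methyl 5-[(S)-5-[5-(1,3-dioxolan-2-yl)furan-3-yl]-2-methylpentyl]furan-3-carboxylate, via B-alkyl-9-BBN 12 (not isolated)
Conditions: 9-BBN-H, THF, 0 °C → rt; then 11, Pd(OAc)2 (3 mol%), SPhos (6 mol%), aq. K3PO4, THF, 60 °C
Reagents that add atoms: 9-borabicyclo[3.3.1]nonane, B1C2CCCC1CCC2 (held only by 12)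
Why: Hydroboration with 9-BBN-H places boron at the terminal carbon of the only alkene (ester and furans do not react at rt), and the B-alkyl Suzuki–Miyaura coupling of 12 with the C4–Br bond of 11 under phosphate activation then forms the sp3–sp2 bond that completes the five-atom link between rings A and B.

Step 7
Reactants: 13
Product: 14 {5-[(S)-5-[5-(1,3-dioxolan-2-yl)furan-3-yl]-2-methylpentyl]furan-3-yl}methanol
Conditions: LiAlH4, THF, 0 °C; H2O/aq. NaOH work-up
Reagents that add atoms: none
Why: Hydride reduction of an ester to a primary alcohol with LiAlH4, a reagent that leaves acetals, furans and the remote stereocentre unchanged.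

Step 8
Reactants: 14
Product: 16 (S)-4-(bromomethyl)-2-{5-[5-(1,3-dioxolan-2-yl)furan-3-yl]-2-methylpentyl}furan, via mesylate 15 (not isolated)
Conditions: Ms2O, Et3N, THF, −20 °C; then LiBr, −20 → 0 °C; cold aq. NaHCO3 work-up, used at once
Reagents that add atoms: lithium bromide, [Li+].[Br-]; methanesulfonic anhydride, CS(=O)(=O)OS(C)(=O)=O (held only by 15)
Why: Sulfonylation of the furylmethyl alcohol followed by SN2 displacement of mesylate by bromide (Finkelstein-type exchange) under non-acidic conditions that spare the dioxolane; the anhydride is used so that no chloride competes.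

Step 9
Reactants: 17 1,3-dithiane; 18 3-(bromomethyl)furan; 16 (S)-4-(bromomethyl)-2-{5-[5-(1,3-dioxolan-2-yl)furan-3-yl]-2-methylpentyl}furan
Product: 22 2-{4-[(S)-5-(4-{[2-(furan-3-ylmethyl)-1,3-dithian-2-yl]methyl}furan-2-yl)-4-methylpentyl]furan-2-yl}-1,3-dioxolane, via 2-lithio-1,3-dithiane 19 (not isolated), via 2-(furan-3-ylmethyl)-1,3-dithiane 20 (not isolated), via 2-lithio-2-(furan-3-ylmethyl)-1,3-dithiane 21 (not isolated)
Conditions: 17 (1.3 equiv), n-BuLi (1.3 equiv), THF, −30 °C; 18 (1.25 equiv), −78 → −20 °C; n-BuLi (1.25 equiv), −30 °C, 2 h; 16 (1.0 equiv), −78 → −20 °C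
Reagents that add atoms: n-butyllithium, [Li]CCCC (lithium held only by 19 and 21)
Why: Butyllithium removes the C2 proton of 17, which two sulfur atoms acidify, and carbanion 19 displaces bromide from 18 by SN2; a second deprotonation of 20 at the same carbon gives carbanion 21, which attacks the CH2Br carbon of 16 in a second SN2 step, so that one carbon forms both new C–C bonds of the tether between ring B and ring C. The closest known reaction type is the Corey–Seebach bis-alkylation of 1,3-dithiane with benzylic or allylic halides. No ring is closed and no stereocentre is formed; the remote (S) carbon bears no acidic hydrogen and is not touched. The selectivity needed is lithiation at dithiane C2 in preference to the alpha-positions of the furans, and substitution at CH2Br in preference to attack on a ring carbon; the first should be secured by the higher kinetic acidity of the dithiane C–H and by never charging butyllithium in excess of dithiane C–H, the second by the soft sulfur-stabilised nucleophile meeting primary bromides that cannot eliminate. Charging 18 first and just short of 17, and making 16 the limiting reagent, should ensure that no 18 survives to compete for 21 and that the valuable bromide is consumed by an excess of 21. The dioxolane and the three furan rings are inert to these organolithium species between −78 and −20 °C.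

Step 10
Reactants: 22
Product: 23 2-{4-[(S)-5-{4-[3-(furan-3-yl)propyl]furan-2-yl}-4-methylpentyl]furan-2-yl}-1,3-dioxolane
Conditions: Raney Ni (W-2, acetone-deactivated), EtOH, rt → 50 °C
Reagents that add atoms: none
Why: Raney nickel desulfurisation of a dithioacetal (Mozingo reduction): both C–S bonds are cleaved on the nickel surface and replaced by C–H, and at moderate temperature without added hydrogen pressure the aromatic furans and the acetal should survive.

Step 11
Reactants: 23
Product: 24 4-[(S)-5-{4-[3-(furan-3-yl)propyl]furan-2-yl}-4-methylpentyl]furan-2-carbaldehyde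
Conditions: PPTS (cat.), acetone/H2O, 40 °C
Reagents that add atoms: water, O
Why: Mild acid-catalysed hydrolysis of an acetal: the furan-stabilised oxocarbenium ion forms readily, so a weak acid that does not open the alkylfurans is enough to release the aldehyde.

Step 12
Reactants: 24; 25 ethyl 2-(triphenyl-λ5-phosphanylidene)propanoate
Product: 26 ethyl (E)-3-{4-[(S)-5-{4-[3-(furan-3-yl)propyl]furan-2-yl}-4-methylpentyl]furan-2-yl}-2-methylprop-2-enoate
Conditions: 25 (1.5 equiv), toluene, 80 °C
Reagents that add atoms: none
Why: Wittig olefination with a stabilised ylide: reversible addition and a product-like transition state should place the ester trans to the furyl group and give the E trisubstituted alkene.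

Step 13
Reactants: 26
Product: 28 (E)-3-{4-[(S)-5-{4-[3-(furan-3-yl)propyl]furan-2-yl}-4-methylpentyl]furan-2-yl}-2-methylprop-2-enoic acid, via lithium carboxylate 27 (not isolated)
Conditions: LiOH·H2O, THF/EtOH/H2O, 40 °C; then 1 M HCl to pH 3, 0 °C
Reagents that add atoms: lithium hydroxide, [Li+].[OH-]
Why: Saponification of the conjugated ethyl ester by hydroxide (acyl–oxygen cleavage) and brief cold acidification, conditions under which the E alkene, the furans and the stereocentre are stable.

**Compound list**

1 | (R)-4-benzyl-3-propanoyl-1,3-oxazolidin-2-one | CCC(=O)N1[C@H](Cc2ccccc2)COC1=O | starting material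
2 | allyl iodide | C=CCI | starting material
3 | sodium Z-enolate of 1 | [Na+].C/C=C(\[O-])N1[C@H](Cc2ccccc2)COC1=O | intermediate
4 | (R)-4-benzyl-3-[(S)-2-methylpent-4-enoyl]-1,3-oxazolidin-2-one | C=CC[C@H](C)C(=O)N1[C@H](Cc2ccccc2)COC1=O | intermediate
5 | (S)-2-methylpent-4-en-1-ol | C=CC[C@H](C)CO | intermediate
6 | (S)-5-iodo-4-methylpent-1-ene | C=CC[C@H](C)CI | intermediate
7 | methyl 5-bromofuran-3-carboxylate | COC(=O)c1coc(Br)c1 | starting material
8 | [(S)-2-methylpent-4-en-1-yl]zinc iodide | C=CC[C@H](C)C[Zn]I | intermediate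
9 | methyl 5-[(S)-2-methylpent-4-en-1-yl]furan-3-carboxylate | COC(=O)c1coc(C[C@@H](C)CC=C)c1 | intermediate
10 | 4-bromo-2-furaldehyde | O=Cc1cc(Br)co1 | starting material
11 | 2-(4-bromofuran-2-yl)-1,3-dioxolane | Brc1coc(C2OCCO2)c1 | intermediate
12 | methyl 5-[(S)-5-(9-borabicyclo[3.3.1]nonan-9-yl)-2-methylpentyl]furan-3-carboxylate | COC(=O)c1coc(C[C@@H](C)CCCB2C3CCCC2CCC3)c1 | intermediate
13 | methyl 5-[(S)-5-[5-(1,3-dioxolan-2-yl)furan-3-yl]-2-methylpentyl]furan-3-carboxylate | COC(=O)c1coc(C[C@@H](C)CCCc2coc(C3OCCO3)c2)c1 | intermediate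
14 | {5-[(S)-5-[5-(1,3-dioxolan-2-yl)furan-3-yl]-2-methylpentyl]furan-3-yl}methanol | OCc1coc(C[C@@H](C)CCCc2coc(C3OCCO3)c2)c1 | intermediate
15 | {5-[(S)-5-[5-(1,3-dioxolan-2-yl)furan-3-yl]-2-methylpentyl]furan-3-yl}methyl methanesulfonate | CS(=O)(=O)OCc1coc(C[C@@H](C)CCCc2coc(C3OCCO3)c2)c1 | intermediate
16 | (S)-4-(bromomethyl)-2-{5-[5-(1,3-dioxolan-2-yl)furan-3-yl]-2-methylpentyl}furan | BrCc1coc(C[C@@H](C)CCCc2coc(C3OCCO3)c2)c1 | intermediate
17 | 1,3-dithiane | C1CSCSC1 | starting material
18 | 3-(bromomethyl)furan | BrCc1ccoc1 | starting material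
19 | 2-lithio-1,3-dithiane | [Li]C1SCCCS1 | intermediate
20 | 2-(furan-3-ylmethyl)-1,3-dithiane | C(c1ccoc1)C1SCCCS1 | intermediate
21 | 2-lithio-2-(furan-3-ylmethyl)-1,3-dithiane | [Li]C1(Cc2ccoc2)SCCCS1 | intermediate
22 | 2-{4-[(S)-5-(4-{[2-(furan-3-ylmethyl)-1,3-dithian-2-yl]methyl}furan-2-yl)-4-methylpentyl]furan-2-yl}-1,3-dioxolane | c1cc(CC2(Cc3coc(C[C@@H](C)CCCc4coc(C5OCCO5)c4)c3)SCCCS2)co1 | intermediate
23 | 2-{4-[(S)-5-{4-[3-(furan-3-yl)propyl]furan-2-yl}-4-methylpentyl]furan-2-yl}-1,3-dioxolane | c1cc(CCCc2coc(C[C@@H](C)CCCc3coc(C4OCCO4)c3)c2)co1 | intermediate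
24 | 4-[(S)-5-{4-[3-(furan-3-yl)propyl]furan-2-yl}-4-methylpentyl]furan-2-carbaldehyde | O=Cc1cc(CCC[C@H](C)Cc2cc(CCCc3ccoc3)co2)co1 | intermediate
25 | ethyl 2-(triphenyl-λ5-phosphanylidene)propanoate | CCOC(=O)C(C)=P(c1ccccc1)(c1ccccc1)c1ccccc1 | starting material
26 | ethyl (E)-3-{4-[(S)-5-{4-[3-(furan-3-yl)propyl]furan-2-yl}-4-methylpentyl]furan-2-yl}-2-methylprop-2-enoate | CCOC(=O)/C(C)=C/c1cc(CCC[C@H](C)Cc2cc(CCCc3ccoc3)co2)co1 | intermediate
27 | lithium (E)-3-{4-[(S)-5-{4-[3-(furan-3-yl)propyl]furan-2-yl}-4-methylpentyl]furan-2-yl}-2-methylprop-2-enoate | [Li+].[O-]C(=O)/C(C)=C/c1cc(CCC[C@H](C)Cc2cc(CCCc3ccoc3)co2)co1 | intermediate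
28 | (E)-3-{4-[(S)-5-{4-[3-(furan-3-yl)propyl]furan-2-yl}-4-methylpentyl]furan-2-yl}-2-methylprop-2-enoic acid | C/C(=C\c1cc(CCC[C@H](C)Cc2cc(CCCc3ccoc3)co2)co1)C(=O)O | target

**Step count and risks**

Total step count: 13. Longest linear sequence: 12 steps (steps 1–4 and 6–13, from compound 1); step 5 is a one-step side branch.

Steps most likely to fail:

Step 9. The second lithiation may be diverted to the alpha-positions of a furan ring, or may stay incomplete, so that bromide 16 is left to decompose; lithium–bromine exchange with homocoupling of the furylmethyl bromides is a further possible loss. The fallback replaces the dithiane by a sulfone and makes one bond at a time. It sets out from 16 (with 18) and comes back at 23. Lithiated methyl phenyl sulfone (n-BuLi, THF, −78 °C) is alkylated with 18 to give 3-[2-(phenylsulfonyl)ethyl]furan F1. Its alpha-sulfonyl carbanion (n-BuLi, THF, −78 °C) is far more acidic than any furan C–H and is alkylated with 16 to give 2-{4-[(4S)-5-{4-[3-(furan-3-yl)-2-(phenylsulfonyl)propyl]furan-2-yl}-4-methylpentyl]furan-2-yl}-1,3-dioxolane F2, a mixture at the sulfonyl carbon that is of no consequence. Reductive desulfonylation with Na(Hg), Na2HPO4, MeOH, −20 °C should then give 23.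

Step 10. Furan rings may be partly saturated or opened on the nickel surface, or sulfur removal may stop halfway. The fallback unmasks the thioacetal and removes the carbonyl under base; it sets out from 22 and comes back at 23. MeI, CaCO3, MeCN/H2O, 40 °C should give the ketone 1-{5-[(2S)-5-[5-(1,3-dioxolan-2-yl)furan-3-yl]-2-methylpentyl]furan-3-yl}-3-(furan-3-yl)propan-2-one F3. Wolff–Kishner reduction in the Huang-Minlon manner (N2H4·H2O, KOH, diethylene glycol, 130 → 200 °C) passes through the hydrazone of that ketone F4 and should give 23; acetal, furans and the remote stereocentre are stable to hot base.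

Step 8. The electron-rich furylmethyl bromide may ionise and polymerise on concentration, and traces of HBr may cleave the dioxolane. The fallback avoids any furylmethyl halide of the ring A/ring B fragment; it sets out from 14 and comes back at 23, which bypasses steps 9 and 10. MnO2, CH2Cl2, rt should oxidise 14 to 5-[(S)-5-[5-(1,3-dioxolan-2-yl)furan-3-yl]-2-methylpentyl]furan-3-carbaldehyde F5. The ylide from [2-(furan-3-yl)ethyl]triphenylphosphonium bromide F6 (from purchased 3-(2-bromoethyl)furan and PPh3, toluene, reflux; then NaN(SiMe3)2, THF, −78 °C → rt) should convert F5 into 2-{4-[(S)-5-{4-[(Z)-3-(furan-3-yl)prop-1-en-1-yl]furan-2-yl}-4-methylpentyl]furan-2-yl}-1,3-dioxolane F7; either alkene isomer serves. Diimide (2-nitrobenzenesulfonylhydrazide, Et3N, CH2Cl2, rt), which does not reduce aromatic furans, should saturate the alkene to 23.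

Further compounds
F1 | step 9 | 3-[2-(phenylsulfonyl)ethyl]furan | O=S(=O)(CCc1ccoc1)c1ccccc1
F2 | step 9 | 2-{4-[(4S)-5-{4-[3-(furan-3-yl)-2-(phenylsulfonyl)propyl]furan-2-yl}-4-methylpentyl]furan-2-yl}-1,3-dioxolane | O=S(=O)(C(Cc1ccoc1)Cc1coc(C[C@@H](C)CCCc2coc(C3OCCO3)c2)c1)c1ccccc1
F3 | step 10 | 1-{5-[(2S)-5-[5-(1,3-dioxolan-2-yl)furan-3-yl]-2-methylpentyl]furan-3-yl}-3-(furan-3-yl)propan-2-one | O=C(Cc1ccoc1)Cc1coc(C[C@@H](C)CCCc2coc(C3OCCO3)c2)c1
F4 | step 10 | hydrazone of ketone F3 | NN=C(Cc1ccoc1)Cc1coc(C[C@@H](C)CCCc2coc(C3OCCO3)c2)c1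
F5 | step 8 | 5-[(S)-5-[5-(1,3-dioxolan-2-yl)furan-3-yl]-2-methylpentyl]furan-3-carbaldehyde | O=Cc1coc(C[C@@H](C)CCCc2coc(C3OCCO3)c2)c1
F6 | step 8 | [2-(furan-3-yl)ethyl]triphenylphosphonium bromide | [Br-].c1ccc(cc1)[P+](CCc1ccoc1)(c1ccccc1)c1ccccc1
F7 | step 8 | 2-{4-[(S)-5-{4-[(Z)-3-(furan-3-yl)prop-1-en-1-yl]furan-2-yl}-4-methylpentyl]furan-2-yl}-1,3-dioxolane | c1cc(C/C=C\c2coc(C[C@@H](C)CCCc3coc(C4OCCO4)c3)c2)co1
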